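Both ring-A C1–carbonyl bonds are formed last, by a two-fold anionic Fries-type O→C aroyl shift. The route exploits that in each ring A the ketone-bearing C1 is ortho to the C6 oxygen: a ring-B aroyl group carried as an ester on C6–O is delivered intramolecularly to C1 once bromine–lithium exchange makes C1 nucleophilic. One operation builds both tetra-ortho-substituted benzophenones and frees the C6 phenols. The precursor is the methylene-bridged bis(aryl bromide) with Br on C1, benzyl on C2–O and the 4-benzyloxy-2-methoxy-6-methylbenzoate on C6–O. Bromine is placed by directed lithiation between the ring-A oxygens; hydrogenolysis ends the synthesis.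

Key step: step 11

Remark on locants: in ring A, C1 carries the ketone (bromine in the precursors), C2–O is the oxygen beside the bridge-bearing carbon C3, C4 carries OMe, C5 is CH, and C6–O is the oxygen remote from the bridge. No compound in the route has a stereocentre.
Assumption: methyl orsellinate, 5-methoxyresorcinol, aqueous formaldehyde and aqueous dimethylamine are purchased.

Step 1
Reactants: 1 methyl orsellinate (methyl 2,4-dihydroxy-6-methylbenzoate)
Product: 2 methyl 4-(benzyloxy)-2-hydroxy-6-methylbenzoate
Conditions: BnBr (1.05 equiv), K2CO3, acetone, reflux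
Reagents that add atoms: benzyl bromide, BrCc1ccccc1
Why: Williamson ether synthesis should be selective for the 4-hydroxyl because the 2-hydroxyl is held in a hydrogen bond to the ester carbonyl and is far less nucleophilic under carbonate in acetone.

Step 2
Reactants: 2 methyl 4-(benzyloxy)-2-hydroxy-6-methylbenzoate
Product: 3 methyl 4-(benzyloxy)-2-methoxy-6-methylbenzoate
Conditions: MeI, K2CO3, DMF, 50 °C
Reagents that add atoms: iodomethane, CI
Why: With the 4-oxygen capped, Williamson methylation in a polar aprotic solvent with excess iodomethane should alkylate the remaining chelated 2-hydroxyl.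

Step 3
Reactants: 3 methyl 4-(benzyloxy)-2-methoxy-6-methylbenzoate
Product: 5 4-(benzyloxy)-2-methoxy-6-methylbenzoic acid, via potassium carboxylate 4 (not isolated)
Conditions: KOH, DMSO/H2O (4:1), 90 °C; then 1 M HCl, 0 °C
Reagents that add atoms: potassium hydroxide, [K+].[OH-]
Why: Saponification of the di-ortho-substituted methyl benzoate needs hot hydroxide in aqueous DMSO, which the benzyl and methyl aryl ethers tolerate, and cold acidification should release the acid.

Step 4
Reactants: 6 5-methoxyresorcinol (5-methoxybenzene-1,3-diol)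
Product: 7 1-methoxy-3,5-bis(methoxymethoxy)benzene
Conditions: MOMCl (2.5 equiv), i-Pr2NEt, CH2Cl2, 0 °C → rt
Reagents that add atoms: chloromethyl methyl ether, COCCl
Why: O-Alkylation of both phenols with the reactive α-chloro ether should give the bis(MOM) acetal, whose two chelating arms later direct the metalation and come off with acid.

Step 5
Reactants: 7 1-methoxy-3,5-bis(methoxymethoxy)benzene
Product: 9 2-bromo-5-methoxy-1,3-bis(methoxymethoxy)benzene, via C2-aryllithium 8 (not isolated)
Conditions: n-BuLi, THF, 0 °C → rt; then BrCH2CH2Br, −78 °C → rt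
Reagents that add atoms: 1,2-dibromoethane, BrCCBr
Why: Directed ortho-metalation should remove the proton between the two OMOM groups, which is flanked by two chelating acetal arms and is favoured over the two sites flanked by one OMOM and one OMe, and bromine transfer from 1,2-dibromoethane to the aryllithium then puts Br on the future ring-A C1, a position that electrophilic bromination of the free phenol would not select.

Step 6
Reactants: 9 2-bromo-5-methoxy-1,3-bis(methoxymethoxy)benzene
Product: 10 2-bromo-5-methoxybenzene-1,3-diol
Conditions: conc. HCl (cat.), MeOH, 50 °C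
Reagents that add atoms: none
Why: Acid-catalysed acetal methanolysis should remove both MOM groups as dimethoxymethane and leave the aryl bromide and the methyl ether untouched.

Step 7
Reactants: 10 2-bromo-5-methoxybenzene-1,3-diol; 11 formaldehyde
Product: 12 2-bromo-4-[(dimethylamino)methyl]-5-methoxybenzene-1,3-diol
Conditions: 40% aq. Me2NH (1.0 equiv), 37% aq. CH2O (1.0 equiv), EtOH, 0 °C → rt
Reagents that add atoms: dimethylamine, CNC
Why: In this phenolic Mannich reaction the iminium ion formed from formaldehyde and dimethylamine can only attack one of the two equivalent free ring carbons of 10, since bromine blocks C2, and with one equivalent of the iminium source the hydrogen-bonded mono-aminomethyl compound should be the main product.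

Step 8
Reactants: 12 2-bromo-4-[(dimethylamino)methyl]-5-methoxybenzene-1,3-diol; 10 2-bromo-5-methoxybenzene-1,3-diol
Product: 14 4,4'-methylenebis(2-bromo-5-methoxybenzene-1,3-diol), via ortho-quinone methide 13 (not isolated)
Conditions: 10 (4 equiv, excess recovered), dioxane, reflux, N2 stream
Reagents that add atoms: none
Why: Thermal loss of dimethylamine from the phenolic Mannich base should release an ortho-quinone methide at low concentration, which is captured by conjugate addition (Friedel–Crafts-type C-alkylation) of the excess 10 through one of its two equivalent free ring carbons, and the excess should suppress further condensation at the one CH left on each ring of 14.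

Step 9
Reactants: 5 4-(benzyloxy)-2-methoxy-6-methylbenzoic acid; 14 4,4'-methylenebis(2-bromo-5-methoxybenzene-1,3-diol)
Product: 16 methylenebis(2-bromo-3-hydroxy-5-methoxy-4,1-phenylene) bis[4-(benzyloxy)-2-methoxy-6-methylbenzoate], via aroyl chloride 15 (not isolated)
Conditions: 5 (2.05 equiv), (COCl)2, DMF (cat.), CH2Cl2, 0 °C → rt, evaporate; then 14, Et3N, DMAP (cat.), CH2Cl2, −20 °C → rt
Reagents that add atoms: none
Why: DMAP-catalysed esterification (nucleophilic acyl substitution) with a di-ortho-substituted aroyl chloride is governed by size, so it should take the two C6 hydroxyls, which have only Br and H as neighbours, and leave the C2 hydroxyls, which are wedged between Br and the diarylmethane bridge and hydrogen-bonded to each other.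

Step 10
Reactants: 16 methylenebis(2-bromo-3-hydroxy-5-methoxy-4,1-phenylene) bis[4-(benzyloxy)-2-methoxy-6-methylbenzoate]
Product: 17 methylenebis[3-(benzyloxy)-2-bromo-5-methoxy-4,1-phenylene] bis[4-(benzyloxy)-2-methoxy-6-methylbenzoate]
Conditions: BnBr, K2CO3, DMF, 40 °C
Reagents that add atoms: benzyl bromide, BrCc1ccccc1
Why: Williamson benzylation should cap the two remaining hindered phenols, while the aryl esters survive because their carbonyls are shielded by the ortho OMe and Me groups and the C2 phenoxide is meta to the ester oxygen, so acyl migration has no path.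

Step 11
Reactants: 17 methylenebis[3-(benzyloxy)-2-bromo-5-methoxy-4,1-phenylene] bis[4-(benzyloxy)-2-methoxy-6-methylbenzoate]
Product: 20 methylenebis[2-(benzyloxy)-6-hydroxy-4-methoxy-3,1-phenylene]bis{[4-(benzyloxy)-2-methoxy-6-methylphenyl]methanone}, via dilithio di-ester 18 (not isolated), via dilithium bis(phenoxide) 19 (not isolated)
Conditions: n-BuLi (2.2 equiv), THF, −78 °C → −20 °C; then 1 M HCl
Reagents that add atoms: none
Why: Bromine–lithium exchange at C1 of each ring A (favoured because the carbanion is flanked by the C2 and C6 oxygens) gives an aryllithium that adds through a four-membered transition state to the carbonyl of the ester on the neighbouring C6–O; collapse of the tetrahedral alkoxide breaks the C6–O–acyl bond, so the aroyl group ends on C1 and C6–O is released as the lithium phenoxide. The closest known reaction type is the anionic Fries (1,3 O→C acyl) rearrangement of ortho-haloaryl esters triggered by halogen–metal exchange. No ring is closed and no stereocentre is formed; two C–C bonds result. Regioselectivity (C1, not C5) is secured because bromine sits only on C1 and the lithiated carbon has the ester as its only ortho electrophile, the other ortho group being a benzyl ether. Chemoselectivity (exchange and intramolecular transfer instead of butyl addition to an ester or to the new ketone) is secured by the ortho OMe and Me groups of ring B, which shield the carbonyl from external nucleophiles, by the low temperature, and by the product ketone being masked as a chelated ortho-phenoxide.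

Step 12
Reactants: 20 methylenebis[2-(benzyloxy)-6-hydroxy-4-methoxy-3,1-phenylene]bis{[4-(benzyloxy)-2-methoxy-6-methylphenyl]methanone}
Product: 21 digriseophene A
Conditions: H2 (1 atm), Pd/C (10%), EtOAc/MeOH, rt
Reagents that add atoms: none
Why: Hydrogenolysis on palladium on carbon should cleave the four benzylic C–O bonds as toluene, while the tetra-ortho-substituted, hydrogen-bonded diaryl ketones and the diarylmethane bridge are not reduced at 1 atm and room temperature.

Compound list
1 | methyl orsellinate (methyl 2,4-dihydroxy-6-methylbenzoate) | COC(=O)c1c(C)cc(O)cc1O | starting material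
2 | methyl 4-(benzyloxy)-2-hydroxy-6-methylbenzoate | COC(=O)c1c(C)cc(OCc2ccccc2)cc1O | intermediate
3 | methyl 4-(benzyloxy)-2-methoxy-6-methylbenzoate | COC(=O)c1c(C)cc(OCc2ccccc2)cc1OC | intermediate
4 | potassium 4-(benzyloxy)-2-methoxy-6-methylbenzoate (not isolated) | [K+].[O-]C(=O)c1c(C)cc(OCc2ccccc2)cc1OC | intermediate
5 | 4-(benzyloxy)-2-methoxy-6-methylbenzoic acid | OC(=O)c1c(C)cc(OCc2ccccc2)cc1OC | intermediate
6 | 5-methoxyresorcinol (5-methoxybenzene-1,3-diol) | COc1cc(O)cc(O)c1 | starting material
7 | 1-methoxy-3,5-bis(methoxymethoxy)benzene | COCOc1cc(OC)cc(OCOC)c1 | intermediate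
8 | 2-lithio-5-methoxy-1,3-bis(methoxymethoxy)benzene (not isolated) | [Li]c1c(OCOC)cc(OC)cc1OCOC | intermediate
9 | 2-bromo-5-methoxy-1,3-bis(methoxymethoxy)benzene | COCOc1cc(OC)cc(OCOC)c1Br | intermediate
10 | 2-bromo-5-methoxybenzene-1,3-diol | COc1cc(O)c(Br)c(O)c1 | intermediate
11 | formaldehyde | C=O | starting material
12 | 2-bromo-4-[(dimethylamino)methyl]-5-methoxybenzene-1,3-diol (Mannich base) | COc1cc(O)c(Br)c(O)c1CN(C)C | intermediate
13 | 2-bromo-3-hydroxy-5-methoxy-6-methylidenecyclohexa-2,4-dien-1-one (ortho-quinone methide, not isolated) | C=C1C(=O)C(Br)=C(O)C=C1OC | intermediate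
14 | 4,4'-methylenebis(2-bromo-5-methoxybenzene-1,3-diol) | COc1cc(O)c(Br)c(O)c1Cc1c(OC)cc(O)c(Br)c1O | intermediate
15 | 4-(benzyloxy)-2-methoxy-6-methylbenzoyl chloride (not isolated) | ClC(=O)c1c(C)cc(OCc2ccccc2)cc1OC | intermediate
16 | methylenebis(2-bromo-3-hydroxy-5-methoxy-4,1-phenylene) bis[4-(benzyloxy)-2-methoxy-6-methylbenzoate] (C6–O di-ester, C2–OH free) | COc1cc(OC(=O)c2c(C)cc(OCc3ccccc3)cc2OC)c(Br)c(O)c1Cc1c(OC)cc(OC(=O)c2c(C)cc(OCc3ccccc3)cc2OC)c(Br)c1O | intermediate
17 | methylenebis[3-(benzyloxy)-2-bromo-5-methoxy-4,1-phenylene] bis[4-(benzyloxy)-2-methoxy-6-methylbenzoate] (key-step precursor) | COc1cc(OC(=O)c2c(C)cc(OCc3ccccc3)cc2OC)c(Br)c(OCc2ccccc2)c1Cc1c(OC)cc(OC(=O)c2c(C)cc(OCc3ccccc3)cc2OC)c(Br)c1OCc1ccccc1 | intermediate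
18 | C1,C1'-dilithio analogue of 17 (not isolated; drawn with both rings exchanged, the rings may exchange and rearrange in turn) | COc1cc(OC(=O)c2c(C)cc(OCc3ccccc3)cc2OC)c([Li])c(OCc2ccccc2)c1Cc1c(OC)cc(OC(=O)c2c(C)cc(OCc3ccccc3)cc2OC)c([Li])c1OCc1ccccc1 | intermediate
19 | dilithium bis(phenoxide) of 20 (not isolated) | COc1cc(O[Li])c(C(=O)c2c(C)cc(OCc3ccccc3)cc2OC)c(OCc2ccccc2)c1Cc1c(OC)cc(O[Li])c(C(=O)c2c(C)cc(OCc3ccccc3)cc2OC)c1OCc1ccccc1 | intermediate
20 | methylenebis[2-(benzyloxy)-6-hydroxy-4-methoxy-3,1-phenylene]bis{[4-(benzyloxy)-2-methoxy-6-methylphenyl]methanone} (key-step product) | COc1cc(O)c(C(=O)c2c(C)cc(OCc3ccccc3)cc2OC)c(OCc2ccccc2)c1Cc1c(OC)cc(O)c(C(=O)c2c(C)cc(OCc3ccccc3)cc2OC)c1OCc1ccccc1 | intermediate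
21 | digriseophene A, methylenebis(2,6-dihydroxy-4-methoxy-3,1-phenylene)bis[(4-hydroxy-2-methoxy-6-methylphenyl)methanone] | COc1cc(O)c(C(=O)c2c(C)cc(O)cc2OC)c(O)c1Cc1c(OC)cc(O)c(C(=O)c2c(C)cc(O)cc2OC)c1O | target

Total step count: 12
Longest linear sequence: 9 steps (steps 4 to 12, from 6); the ring-B branch (steps 1 to 3) joins at step 9.

Steps most likely to fail

1. Step 11. The C1 aryllithium may be protonated before it reaches the ester, butyllithium may add to an ester carbonyl, or the second ring may fail to rearrange once the first phenoxide has formed and aggregates. The fallback sets out from 14 (and uses 3) and comes back to the route at 21; it makes the ketone bonds by addition to an aldehyde and oxidation instead of acyl transfer. Compound 14 is perbenzylated (BnBr, K2CO3, DMF) to 1,1'-methylenebis[2,4-bis(benzyloxy)-3-bromo-6-methoxybenzene] F1. Ester 3 is reduced (LiAlH4, THF, 0 °C) to [4-(benzyloxy)-2-methoxy-6-methylphenyl]methanol F2, which is oxidised (MnO2, CH2Cl2) to 4-(benzyloxy)-2-methoxy-6-methylbenzaldehyde F3. Double bromine–lithium exchange of F1 (n-BuLi, THF, −78 °C) should give the dilithio species F4, which is quenched with F3 to give the bis(diarylmethanol) F5 as a mixture of diastereomers at the two carbinol carbons, both of which are removed in the next operation. Oxidation (2-iodoxybenzoic acid, EtOAc, 70 °C) should give the hexa-O-benzyl diketone F6, and hydrogenolysis (H2, Pd/C) of its six benzyl ethers gives 21.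

2. Step 9. The size difference between the C6 and C2 hydroxyls may not give clean discrimination, so that acylation at C2–O and over-acylation accompany the wanted bis-esterification. The fallback sets out from 14 and comes back at 17; it reverses the order of capping by means of a temporary bulky silyl group. TIPSCl (2.2 equiv) with imidazole in DMF should silylate only the open C6 hydroxyls to give 2,2'-methylenebis{6-bromo-3-methoxy-5-[(triisopropylsilyl)oxy]phenol} F7. Benzylation of the C2 hydroxyls (BnBr, K2CO3, acetone, reflux) gives 1,1'-methylenebis{2-(benzyloxy)-3-bromo-6-methoxy-4-[(triisopropylsilyl)oxy]benzene} F8. Tetrabutylammonium fluoride (THF, 0 °C) then frees the C6 hydroxyls to give 4,4'-methylenebis[3-(benzyloxy)-2-bromo-5-methoxyphenol] F9. These are now the only hydroxyls, and acylation with 15, prepared from 5 as in step 9 (Et3N, DMAP, CH2Cl2), gives 17.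

3. Step 8. Release of the quinone methide may be sluggish or unselective: the Mannich base, held by its O–H···N hydrogen bond, may lose dimethylamine only at temperatures at which it also alkylates itself or the product through their remaining activated ring CH, so that oligomers grow at the expense of 14. The fallback sets out from 10 and comes back at 14; it drops the amine and joins the rings by a direct one-pot phenol–formaldehyde condensation. A large excess of 10 (recovered afterwards) is treated with aqueous formaldehyde 11 and catalytic NaOH (MeOH/H2O, 0 °C → rt), which should give 2-bromo-4-(hydroxymethyl)-5-methoxybenzene-1,3-diol F10 in the flask. F10 loses water under these conditions or on mild acidification, and the resulting ortho-quinone methide 13 is intercepted at once by the surrounding 10 to give 14.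

Further compounds
F1 | step 11 | 1,1'-methylenebis[2,4-bis(benzyloxy)-3-bromo-6-methoxybenzene] | COc1cc(OCc2ccccc2)c(Br)c(OCc2ccccc2)c1Cc1c(OC)cc(OCc2ccccc2)c(Br)c1OCc1ccccc1
F2 | step 11 | [4-(benzyloxy)-2-methoxy-6-methylphenyl]methanol | COc1cc(OCc2ccccc2)cc(C)c1CO
F3 | step 11 | 4-(benzyloxy)-2-methoxy-6-methylbenzaldehyde | COc1cc(OCc2ccccc2)cc(C)c1C=O
F4 | step 11 | dilithio species from F1 (lithium in place of both bromines) | COc1cc(OCc2ccccc2)c([Li])c(OCc2ccccc2)c1Cc1c(OC)cc(OCc2ccccc2)c([Li])c1OCc1ccccc1
F5 | step 11 | methylenebis[2,6-bis(benzyloxy)-4-methoxy-3,1-phenylene]bis{[4-(benzyloxy)-2-methoxy-6-methylphenyl]methanol}, mixture of diastereomers | COc1cc(OCc2ccccc2)c(C(O)c2c(C)cc(OCc3ccccc3)cc2OC)c(OCc2ccccc2)c1Cc1c(OC)cc(OCc2ccccc2)c(C(O)c2c(C)cc(OCc3ccccc3)cc2OC)c1OCc1ccccc1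
F6 | step 11 | methylenebis[2,6-bis(benzyloxy)-4-methoxy-3,1-phenylene]bis{[4-(benzyloxy)-2-methoxy-6-methylphenyl]methanone} | COc1cc(OCc2ccccc2)c(C(=O)c2c(C)cc(OCc3ccccc3)cc2OC)c(OCc2ccccc2)c1Cc1c(OC)cc(OCc2ccccc2)c(C(=O)c2c(C)cc(OCc3ccccc3)cc2OC)c1OCc1ccccc1
F7 | step 9 | 2,2'-methylenebis{6-bromo-3-methoxy-5-[(triisopropylsilyl)oxy]phenol} | COc1cc(O[Si](C(C)C)(C(C)C)C(C)C)c(Br)c(O)c1Cc1c(OC)cc(O[Si](C(C)C)(C(C)C)C(C)C)c(Br)c1O
F8 | step 9 | 1,1'-methylenebis{2-(benzyloxy)-3-bromo-6-methoxy-4-[(triisopropylsilyl)oxy]benzene} | COc1cc(O[Si](C(C)C)(C(C)C)C(C)C)c(Br)c(OCc2ccccc2)c1Cc1c(OC)cc(O[Si](C(C)C)(C(C)C)C(C)C)c(Br)c1OCc1ccccc1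
F9 | step 9 | 4,4'-methylenebis[3-(benzyloxy)-2-bromo-5-methoxyphenol] | COc1cc(O)c(Br)c(OCc2ccccc2)c1Cc1c(OC)cc(O)c(Br)c1OCc1ccccc1
F10 | step 8 | 2-bromo-4-(hydroxymethyl)-5-methoxybenzene-1,3-diol | COc1cc(O)c(Br)c(O)c1CO
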